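The synthesis rests on disconnecting the C5–C6 bond (germacrane numbering) of the ten-membered carbocycle, between oxirane carbon C5 and C6, the carbinol carbon of the γ-lactone ring. Forward, an intramolecular Nozaki–Hiyama–Kishi reaction of an open-chain (E)-alkenyl iodide (C5) with a C6 aldehyde closes the cyclodecadiene, sets C6 and leaves the C4=C5 alkene for the final epoxidation; the new C6 hydroxyl then captures the adjacent acrylate ester (C12) as the trans-fused α-methylene lactone. The step exploits that C6 is an allylic carbinol once the C4–C5 oxirane is read as an alkene. The precursor already holds C7, C8, C9 (D-malate, indium allylation) and the epoxy ester.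

Key step: step 16

Remark: carbons are numbered as in germacranolides (C1–C10 ring, C11–C13 lactone carbons, C14 ester carbon, C15 methyl); 2-[(4-methoxybenzyl)oxy]acetaldehyde is taken as a catalogue compound.

Step 1
Reactants: 1 pent-4-yn-1-ol
Product: 3 (E)-5-iodo-4-methylpent-4-en-1-ol, via alkenylalane 2 (not isolated)
Conditions: AlMe3 (3 equiv), Cp2ZrCl2 (0.25 equiv), CH2Cl2, 0 °C to rt; then I2, THF, −30 to 0 °C
Reagents that add atoms: trimethylaluminium, C[Al](C)C; iodine, II
Why: Negishi carboalumination adds methyl and aluminium syn across the terminal alkyne with aluminium on the terminal carbon, and iodinolysis with retention should give the (E)-alkenyl iodide, which fixes C15 and the C4=C5 geometry.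

Step 2
Reactants: 3 (E)-5-iodo-4-methylpent-4-en-1-ol
Product: 4 (E)-5-iodo-4-methylpent-4-enal (fragment A)
Conditions: Dess–Martin periodinane, NaHCO3, CH2Cl2, 0 °C to rt
Reagents that add atoms: none
Why: Dess–Martin oxidation of a primary alcohol to the aldehyde is neutral and leaves the alkenyl iodide untouched.

Step 3
Reactants: 5 dimethyl (R)-malate
Product: 6 methyl (3R)-3,4-dihydroxybutanoate
Conditions: BH3·SMe2 (1.05 equiv), NaBH4 (5 mol %), THF, 0 °C to rt; MeOH quench
Reagents that add atoms: none
Why: Hydroxyl-directed borane reduction through a cyclic alkoxyborane should reduce only the ester next to the carbinol, so C8 reaches the alcohol level, C14 stays a methyl ester and the C9 stereocentre of the chiral pool is untouched.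

Step 4
Reactants: 6 methyl (3R)-3,4-dihydroxybutanoate
Product: 7 methyl (3R)-3,4-bis(triethylsilyloxy)butanoate
Conditions: Et3SiCl (2.4 equiv), imidazole, DMF, 0 °C to rt
Reagents that add atoms: chlorotriethylsilane, CC[Si](Cl)(CC)CC
Why: Standard silylation protects the C9 hydroxyl and puts a primary triethylsilyl ether on C8 that can later be oxidised directly.

Step 5
Reactants: 7 methyl (3R)-3,4-bis(triethylsilyloxy)butanoate; 4 (E)-5-iodo-4-methylpent-4-enal
Product: 9 methyl (6E)-2-[(1R)-1,2-bis(triethylsilyloxy)ethyl]-3-hydroxy-7-iodo-6-methylhept-6-enoate (mixture at C2 and C3), via lithium enolate 8 (not isolated)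
Conditions: LiN(iPr)2 (1.1 equiv), THF, −78 °C; then 4, −78 °C; sat. NH4Cl at −78 °C
Reagents that add atoms: none
Why: Lithium ester enolate aldol addition at −78 °C (where β-silyloxy elimination is slow) forms the C10–C1 bond, and the two new stereocentres need no control because both are removed in the next step.

Step 6
Reactants: 9 aldol adduct
Product: 11 methyl (2E,6E)-2-[(1R)-1,2-bis(triethylsilyloxy)ethyl]-7-iodo-6-methylhepta-2,6-dienoate, via mesylate 10 (not isolated)
Conditions: MsCl, Et3N, CH2Cl2, 0 °C; then DBU, rt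
Reagents that add atoms: none
Why: Mesylation and E1cB elimination should give the thermodynamically preferred tiglate-type enoate with the chain trans to the ester, which is the C1=C10 geometry of the target (C2 cis to C9).

Step 7
Reactants: 11 bis-silyl dienoate
Product: 13 methyl (2E,6E)-7-iodo-6-methyl-2-[(1R)-2-oxo-1-(triethylsilyloxy)ethyl]hepta-2,6-dienoate (fragment B), via alkoxysulfonium chloride 12 (not isolated)
Conditions: (COCl)2 (4 equiv), DMSO (8 equiv), CH2Cl2, −78 to −40 °C; then Et3N, −78 to −20 °C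
Reagents that add atoms: none
Why: Under Swern conditions a primary triethylsilyl ether is cleaved by the chlorosulfonium salt and oxidised in the same flask while the secondary one survives, so the α-silyloxy aldehyde forms without a free γ-hydroxy ester that could lactonise; the cold quench should preserve C9.

Step 8
Reactants: 14 2-[(4-methoxybenzyl)oxy]acetaldehyde; 15 methyl acrylate
Product: 16 methyl 3-hydroxy-4-[(4-methoxybenzyl)oxy]-2-methylidenebutanoate (racemic)
Conditions: DABCO (0.5 equiv), 1,4-dioxane/H2O (1:1), rt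
Reagents that add atoms: none
Why: Morita–Baylis–Hillman reaction of an α-alkoxy aldehyde with methyl acrylate; the racemic carbinol centre is erased in the next step.

Step 9
Reactants: 16 Baylis–Hillman alcohol
Product: 17 methyl (2Z)-2-(bromomethyl)-4-[(4-methoxybenzyl)oxy]but-2-enoate (fragment C)
Conditions: NBS, Me2S, CH2Cl2, 0 °C (reagent pre-formed); then 16, 0 °C to rt
Reagents that add atoms: N-bromosuccinimide, O=C1CCC(=O)N1Br
Why: Corey–Kim-type bromination of Baylis–Hillman alcohols proceeds with allylic transposition (SN2′) to the thermodynamically favoured (Z)-2-(bromomethyl)enoate.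

Step 10
Reactants: 18 (2E)-2-methylbut-2-en-1-ol
Product: 19 [(2R,3R)-2,3-dimethyloxiran-2-yl]methanol
Conditions: Ti(OiPr)4 (10 mol %), D-(−)-diethyl tartrate (12 mol %), tBuOOH, 4 Å molecular sieves, CH2Cl2, −20 °C
Reagents that add atoms: tert-butyl hydroperoxide, CC(C)(C)OO
Why: Sharpless asymmetric epoxidation with the D-(−)-tartrate should deliver oxygen to the face that gives the (2R,3R)-epoxy alcohol, the cis relationship of the two methyl groups following from the (E)-alkene.

Step 11
Reactants: 19 [(2R,3R)-2,3-dimethyloxiran-2-yl]methanol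
Product: 20 (2S,3R)-2,3-dimethyloxirane-2-carboxylic acid
Conditions: RuCl3 (2 mol %), NaIO4 (3 equiv), CCl4/MeCN/H2O (2:2:3), rt
Reagents that add atoms: water, O
Why: Catalytic ruthenium tetroxide oxidation of a primary epoxy alcohol to the glycidic acid leaves the oxirane and both stereocentres intact (the descriptor at C2 changes only by priority).

Step 12
Reactants: 13 aldehyde (fragment B); 17 allylic bromide (fragment C)
Product: 22 dimethyl (3S,4S,5R,6E)-4-hydroxy-6-[(4E)-5-iodo-4-methylpent-4-en-1-ylidene]-3-{[(4-methoxybenzyl)oxy]methyl}-2-methylidene-5-(triethylsilyloxy)heptanedioate, via allylindium 21 (not isolated)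
Conditions: In powder (1.5 equiv), THF/H2O (1:1), rt
Reagents that add atoms: none
Why: Indium-mediated Barbier allylation: the 2-(methoxycarbonyl)allylindium adds through its γ-carbon (C7) in a chair-like transition state that should give the syn C7/C8 relationship (C6 and O8 syn along C11–C7–C8–C9), while Felkin–Anh attack anti to the C9 silyloxy group sets C8 (8,9-anti).

Step 13
Reactants: 22 homoallylic alcohol; 20 (2S,3R)-2,3-dimethyloxirane-2-carboxylic acid
Product: 24 dimethyl (3S,4S,5R,6E)-4-{[(2S,3R)-2,3-dimethyloxirane-2-carbonyl]oxy}-6-[(4E)-5-iodo-4-methylpent-4-en-1-ylidene]-3-{[(4-methoxybenzyl)oxy]methyl}-2-methylidene-5-(triethylsilyloxy)heptanedioate, via mixed anhydride 23 (not isolated)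
Conditions: 20, 2,4,6-trichlorobenzoyl chloride, Et3N, toluene, rt; then 22, DMAP, toluene, rt to 40 °C
Reagents that add atoms: none
Why: Yamaguchi esterification through the mixed anhydride should acylate the hindered C8 alcohol without touching any stereocentre, and it blocks the C8 hydroxyl from lactonising onto C12.

Step 14
Reactants: 24 epoxy ester
Product: 25 dimethyl (3S,4S,5R,6E)-4-{[(2S,3R)-2,3-dimethyloxirane-2-carbonyl]oxy}-3-(hydroxymethyl)-6-[(4E)-5-iodo-4-methylpent-4-en-1-ylidene]-2-methylidene-5-(triethylsilyloxy)heptanedioate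
Conditions: DDQ, CH2Cl2/pH 7 phosphate buffer (10:1), 0 °C
Reagents that add atoms: none
Why: Oxidative cleavage of the 4-methoxybenzyl ether by DDQ is orthogonal to the silyl ether, the esters, the oxirane and the alkenyl iodide; the buffered, cold conditions should keep the γ-hydroxy acrylate from lactonising.

Step 15
Reactants: 25 primary alcohol
Product: 26 dimethyl (3R,4S,5R,6E)-4-{[(2S,3R)-2,3-dimethyloxirane-2-carbonyl]oxy}-3-formyl-6-[(4E)-5-iodo-4-methylpent-4-en-1-ylidene]-2-methylidene-5-(triethylsilyloxy)heptanedioate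
Conditions: Dess–Martin periodinane, NaHCO3, CH2Cl2, 0 °C; filtered and used at once
Reagents that add atoms: none
Why: Buffered Dess–Martin oxidation should give the enolisable β,γ-unsaturated C6 aldehyde under neutral conditions, and it is taken on without chromatography to keep C7 intact.

Step 16
Reactants: 26 aldehyde
Product: 29 C9-silyl macrocyclic lactone (ten-membered carbocycle, C4=C5 E, trans-fused α-methylene-γ-lactone), via alkenylchromium 27 (not isolated), via hydroxy ester 28 (not isolated)
Conditions: CrCl2 (10 equiv), NiCl2 (0.1 equiv), DMSO, 2 mM, slow addition of 26, rt; aqueous work-up; then PPTS (cat.), CH2Cl2, rt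
Reagents that add atoms: none
Why: Zerovalent nickel, made from NiCl2 by divalent chromium, inserts into the C5–I bond and hands the alkenyl group with retention of its (E) geometry to trivalent chromium (27), which adds to the C6 aldehyde; the freed C6 hydroxyl of 28 then displaces methanol from the C12 ester under mild acid. The closest known reaction type is the intramolecular Nozaki–Hiyama–Kishi macrocyclisation, followed by lactonisation of a γ-hydroxy acrylate. The ten-membered carbocycle closes by a 10-exo-trig addition to the carbonyl group and the γ-lactone by a 5-exo-trig acyl substitution. C6 is the only new stereocentre and is controlled by C7 and C8: the alkenyl carbon should approach anti to the C7–C8 bond (Felkin–Anh, 1,2-syn to C11) and the new C–O bond should end up 1,3-anti to the C8 ester, with H6 in the plane of the C4=C5 alkene to avoid A(1,3) strain against C15, which is the H6/H7-anti arrangement of the trans-fused lactone. The step needs the organochromium to choose the aldehyde over four esters and the oxirane, which its low basicity and nucleophilicity secure, and ring closure to beat oligomerisation, which high dilution and the turn imposed by the C1=C10 enoate (C2 cis to C9) should favour. Because 26 is enolisable at C7 it is cyclised directly after its preparation.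

Step 17
Reactants: 29 C9-silyl macrocyclic lactone
Product: 30 C9-hydroxy macrocyclic lactone (4,5-deoxy target)
Conditions: HF·pyridine, pyridine, THF, 0 °C to rt
Reagents that add atoms: none
Why: Buffered fluoride desilylation should cleave the secondary triethylsilyl ether without acyl migration from O8 or conjugate addition to the methylene lactone.

Step 18
Reactants: 30 C9-hydroxy macrocyclic lactone
Product: 31 target CNP0262846.1
Conditions: mCPBA (1.1 equiv), NaHCO3, CH2Cl2, 0 °C
Reagents that add atoms: 3-chloroperbenzoic acid, OOC(=O)c1cccc(Cl)c1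
Why: Prilezhaev epoxidation should occur only at the electron-rich trisubstituted C4=C5 alkene (the two other alkenes are conjugated to carbonyl groups) and from its exposed outer face, which is syn to the C6–O bond because H6 lies in the alkene plane (A(1,3) strain with C15) and the ring chain covers the other face, giving the (4R,5R) trans-oxirane.

Compound list
1 | pent-4-yn-1-ol | C#CCCCO | starting material
2 | alkenylalane: dimethylaluminium alkoxide of (E)-5-(dimethylalumanyl)-4-methylpent-4-en-1-ol | C[Al](C)OCCC/C(C)=C/[Al](C)C | intermediate (not isolated)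
3 | (E)-5-iodo-4-methylpent-4-en-1-ol | OCCC/C(C)=C/I | intermediate
4 | (E)-5-iodo-4-methylpent-4-enal (fragment A) | O=CCC/C(C)=C/I | intermediate
5 | dimethyl (R)-malate | COC(=O)C[C@@H](O)C(=O)OC | starting material
6 | methyl (3R)-3,4-dihydroxybutanoate | COC(=O)C[C@@H](O)CO | intermediate
7 | methyl (3R)-3,4-bis(triethylsilyloxy)butanoate | COC(=O)C[C@@H](O[Si](CC)(CC)CC)CO[Si](CC)(CC)CC | intermediate
8 | lithium enolate of 7 | COC(O[Li])=C[C@@H](O[Si](CC)(CC)CC)CO[Si](CC)(CC)CC | intermediate (not isolated)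
9 | methyl (6E)-2-[(1R)-1,2-bis(triethylsilyloxy)ethyl]-3-hydroxy-7-iodo-6-methylhept-6-enoate, mixture at C2 and C3 | COC(=O)C(C(O)CC/C(C)=C/I)[C@@H](O[Si](CC)(CC)CC)CO[Si](CC)(CC)CC | intermediate
10 | 3-methanesulfonate of 9 | COC(=O)C(C(OS(C)(=O)=O)CC/C(C)=C/I)[C@@H](O[Si](CC)(CC)CC)CO[Si](CC)(CC)CC | intermediate (not isolated)
11 | methyl (2E,6E)-2-[(1R)-1,2-bis(triethylsilyloxy)ethyl]-7-iodo-6-methylhepta-2,6-dienoate | COC(=O)/C(=C/CC/C(C)=C/I)[C@@H](O[Si](CC)(CC)CC)CO[Si](CC)(CC)CC | intermediate
12 | dimethyl(alkoxy)sulfonium chloride of the C8 oxygen of 11 (primary silyl group replaced by SMe2+) | C[S+](C)OC[C@H](O[Si](CC)(CC)CC)/C(C(=O)OC)=C\CC/C(C)=C/I.[Cl-] | intermediate (not isolated)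
13 | methyl (2E,6E)-7-iodo-6-methyl-2-[(1R)-2-oxo-1-(triethylsilyloxy)ethyl]hepta-2,6-dienoate (fragment B) | COC(=O)/C(=C/CC/C(C)=C/I)[C@@H](O[Si](CC)(CC)CC)C=O | intermediate
14 | 2-[(4-methoxybenzyl)oxy]acetaldehyde | COc1ccc(COCC=O)cc1 | starting material
15 | methyl acrylate | C=CC(=O)OC | starting material
16 | methyl 3-hydroxy-4-[(4-methoxybenzyl)oxy]-2-methylidenebutanoate (racemic) | COC(=O)C(=C)C(O)COCc1ccc(OC)cc1 | intermediate
17 | methyl (2Z)-2-(bromomethyl)-4-[(4-methoxybenzyl)oxy]but-2-enoate (fragment C) | COC(=O)/C(CBr)=C/COCc1ccc(OC)cc1 | intermediate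
18 | (2E)-2-methylbut-2-en-1-ol | C/C=C(\C)CO | starting material
19 | [(2R,3R)-2,3-dimethyloxiran-2-yl]methanol | OC[C@@]1(C)O[C@@H]1C | intermediate
20 | (2S,3R)-2,3-dimethyloxirane-2-carboxylic acid | OC(=O)[C@@]1(C)O[C@@H]1C | intermediate
21 | allylindium dibromide derived from 17 (In in place of Br) | COC(=O)/C(C[In](Br)Br)=C/COCc1ccc(OC)cc1 | intermediate (not isolated)
22 | dimethyl (3S,4S,5R,6E)-4-hydroxy-6-[(4E)-5-iodo-4-methylpent-4-en-1-ylidene]-3-{[(4-methoxybenzyl)oxy]methyl}-2-methylidene-5-(triethylsilyloxy)heptanedioate | C=C(C(=O)OC)[C@@H](COCc1ccc(OC)cc1)[C@H](O)[C@H](O[Si](CC)(CC)CC)/C(C(=O)OC)=C\CC/C(C)=C/I | intermediate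
23 | (2S,3R)-2,3-dimethyloxirane-2-carboxylic 2,4,6-trichlorobenzoic anhydride | O=C(OC(=O)c1c(Cl)cc(Cl)cc1Cl)[C@@]1(C)O[C@@H]1C | intermediate (not isolated)
24 | dimethyl (3S,4S,5R,6E)-4-{[(2S,3R)-2,3-dimethyloxirane-2-carbonyl]oxy}-6-[(4E)-5-iodo-4-methylpent-4-en-1-ylidene]-3-{[(4-methoxybenzyl)oxy]methyl}-2-methylidene-5-(triethylsilyloxy)heptanedioate | C=C(C(=O)OC)[C@@H](COCc1ccc(OC)cc1)[C@H](OC(=O)[C@@]1(C)O[C@@H]1C)[C@H](O[Si](CC)(CC)CC)/C(C(=O)OC)=C\CC/C(C)=C/I | intermediate
25 | dimethyl (3S,4S,5R,6E)-4-{[(2S,3R)-2,3-dimethyloxirane-2-carbonyl]oxy}-3-(hydroxymethyl)-6-[(4E)-5-iodo-4-methylpent-4-en-1-ylidene]-2-methylidene-5-(triethylsilyloxy)heptanedioate | C=C(C(=O)OC)[C@@H](CO)[C@H](OC(=O)[C@@]1(C)O[C@@H]1C)[C@H](O[Si](CC)(CC)CC)/C(C(=O)OC)=C\CC/C(C)=C/I | intermediate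
26 | dimethyl (3R,4S,5R,6E)-4-{[(2S,3R)-2,3-dimethyloxirane-2-carbonyl]oxy}-3-formyl-6-[(4E)-5-iodo-4-methylpent-4-en-1-ylidene]-2-methylidene-5-(triethylsilyloxy)heptanedioate | C=C(C(=O)OC)[C@@H](C=O)[C@H](OC(=O)[C@@]1(C)O[C@@H]1C)[C@H](O[Si](CC)(CC)CC)/C(C(=O)OC)=C\CC/C(C)=C/I | intermediate
27 | alkenylchromium dichloride derived from 26 (C5–CrCl2 in place of C5–I, E) | C=C(C(=O)OC)[C@@H](C=O)[C@H](OC(=O)[C@@]1(C)O[C@@H]1C)[C@H](O[Si](CC)(CC)CC)/C(C(=O)OC)=C\CC/C(C)=C/[Cr](Cl)Cl | intermediate (not isolated)
28 | hydroxy ester: cyclodeca-1(10),4-diene with C6–OH, C7 bearing C(=CH2)CO2Me, C8 epoxy ester, C9 OSiEt3, C10 CO2Me; C6 to C9 configured as in 31 | C=C(C(=O)OC)[C@@H]1[C@H](OC(=O)[C@@]2(C)O[C@@H]2C)[C@H](O[Si](CC)(CC)CC)/C(C(=O)OC)=C\CC/C(C)=C/[C@H]1O | intermediate (not isolated)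
29 | C9-silyl macrocyclic lactone: germacra-1(10),4,11(13)-trien-12,6-olide with C4=C5 E, C1=C10 with C2 cis to C9, 8-O-[(2S,3R)-2,3-dimethyloxirane-2-carbonyl], 9-OSiEt3, C14 as CO2Me; C6 to C9 configured as in 31 | C=C1C(=O)O[C@H]2[C@H]1[C@H](OC(=O)[C@@]1(C)O[C@@H]1C)[C@H](O[Si](CC)(CC)CC)/C(C(=O)OC)=C\CC/C(C)=C/2 | intermediate
30 | C9-hydroxy macrocyclic lactone (29 without the silyl group; 4,5-deoxy target) | C=C1C(=O)O[C@H]2[C@H]1[C@H](OC(=O)[C@@]1(C)O[C@@H]1C)[C@H](O)/C(C(=O)OC)=C\CC/C(C)=C/2 | intermediate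
31 | target CNP0262846.1: germacra-1(10),11(13)-dien-12,6-olide with (4R,5R)-4,5-oxirane, 6S,7R,8S,9R, 8-O-[(2S,3R)-2,3-dimethyloxirane-2-carbonyl], 9-OH, C14 as CO2Me, C2 cis to C9 on C1=C10 | C=C1C(=O)O[C@H]2[C@H]1[C@H](OC(=O)[C@@]1(C)O[C@@H]1C)[C@H](O)/C(C(=O)OC)=C\CC[C@@]1(C)O[C@H]21 | target

Total step count: 18. Longest linear sequence: 12 steps (steps 1, 2, 5, 6, 7, 12, 13, 14, 15, 16, 17, 18).

Steps most likely to fail

Step 16 (ring closure). The aldehyde 26 may be consumed by enolisation at C7 (migration of the C11=C13 double bond into conjugation, β-elimination of the C8 ester) faster than the slow ten-membered ring closure takes place. The fallback sets out from 24 and comes back at 29. Conjugate addition of thiophenol (PhSH, Et3N cat., CH2Cl2, 0 °C) masks the acrylate as the β-phenylthio ester F1 (mixture at C11). DDQ then frees the primary alcohol F2, and Dess–Martin oxidation gives the aldehyde F3, now an ordinary α-branched aldehyde that tolerates slow addition and long reaction times. The same CrCl2/NiCl2 closure of the C5–C6 bond with lactonisation should give the phenylthiomethyl lactone F4. NaIO4 (MeOH/H2O, 0 °C) oxidises it to the sulfoxide F5, whose thermal syn-elimination (toluene, CaCO3, 90 °C) restores the α-methylene lactone 29.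

Step 12 (allylation). Relative stereocontrol may be lost through open or chelated transition states that erode the syn and Felkin preferences, and the allylindium may undergo β-elimination of the ether oxygen. The fallback sets out from 17 and comes back at 22. Borylation with bis(pinacolato)diboron under Pd2(dba)3 catalysis (toluene, 50 °C) converts 17 into the allylboronate F6. Its Sc(OTf)3-catalysed allylboration of 13 (toluene, −78 to 0 °C) runs through a closed, boron-centred chair transition state that ties the syn outcome to the geometry of the reagent, and hydrolytic work-up should give 22.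

Step 18 (epoxidation). Facial selectivity of the peripheral attack on C4=C5 may be poor if the ring of 30 populates more than one conformer. The fallback sets out from 28 and comes back at 31. The hydroxy ester 28 is isolated by leaving out the PPTS stage of step 16, and hydroxyl-directed epoxidation (VO(acac)2, tBuOOH, CH2Cl2, 0 °C; threo-selective because C15 is cis to C6) gives the epoxy alcohol F7. PPTS lactonisation then gives the silyl epoxy lactone F8, and HF·pyridine removes the silyl group to give 31.

Further compounds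
F1 | step 16 | thiophenol adduct of 24 (C13–SPh, mixture at C11) | COC(=O)C(CSc1ccccc1)[C@@H](COCc1ccc(OC)cc1)[C@H](OC(=O)[C@@]1(C)O[C@@H]1C)[C@H](O[Si](CC)(CC)CC)/C(C(=O)OC)=C\CC/C(C)=C/I
F2 | step 16 | primary alcohol from F1 (C6–OH) | COC(=O)C(CSc1ccccc1)[C@@H](CO)[C@H](OC(=O)[C@@]1(C)O[C@@H]1C)[C@H](O[Si](CC)(CC)CC)/C(C(=O)OC)=C\CC/C(C)=C/I
F3 | step 16 | C6 aldehyde from F2 | COC(=O)C(CSc1ccccc1)[C@@H](C=O)[C@H](OC(=O)[C@@]1(C)O[C@@H]1C)[C@H](O[Si](CC)(CC)CC)/C(C(=O)OC)=C\CC/C(C)=C/I
F4 | step 16 | α-(phenylthiomethyl) macrocyclic lactone (29 with C11–CH2SPh in place of C11=CH2) | c1ccccc1SCC1C(=O)O[C@H]2[C@H]1[C@H](OC(=O)[C@@]1(C)O[C@@H]1C)[C@H](O[Si](CC)(CC)CC)/C(C(=O)OC)=C\CC/C(C)=C/2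
F5 | step 16 | sulfoxide of F4 | O=S(c1ccccc1)CC1C(=O)O[C@H]2[C@H]1[C@H](OC(=O)[C@@]1(C)O[C@@H]1C)[C@H](O[Si](CC)(CC)CC)/C(C(=O)OC)=C\CC/C(C)=C/2
F6 | step 12 | methyl (2E)-4-[(4-methoxybenzyl)oxy]-2-[(4,4,5,5-tetramethyl-1,3,2-dioxaborolan-2-yl)methyl]but-2-enoate | COC(=O)/C(CB1OC(C)(C)C(C)(C)O1)=C/COCc1ccc(OC)cc1
F7 | step 18 | (4R,5R)-4,5-epoxide of hydroxy ester 28 | C=C(C(=O)OC)[C@@H]1[C@H](OC(=O)[C@@]2(C)O[C@@H]2C)[C@H](O[Si](CC)(CC)CC)/C(C(=O)OC)=C\CC[C@@]2(C)O[C@@H]2[C@H]1O
F8 | step 18 | 9-O-triethylsilyl ether of target 31 | C=C1C(=O)O[C@H]2[C@H]1[C@H](OC(=O)[C@@]1(C)O[C@@H]1C)[C@H](O[Si](CC)(CC)CC)/C(C(=O)OC)=C\CC[C@@]1(C)O[C@H]21
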